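Labels: rings A/C/B are the 6-linked flavone. Rings A''/C''/B'' are the 8''-linked flavone.

**Plan**
- **Cuts, in retrosynthetic order:** first the O-alkyl bonds at O5 and O7 (isopropyl) and O5'' (methyl). Then C4–C4a and C4''–C4a'' together, which opens both pyranones to a bis(3-aryloxy-3-arylacrylic acid). Then the two O1–C2 enol-ether bonds, giving a biphenyl-2',4-diol and two arylpropiolates. Then C8a–O1 of ring A, and last the C6–C8'' biaryl bond.
- **Enabling feature:** in the open precursor the oxygen on C8a lies para to the axis on a 2,6-diisopropoxy ring A. Its two ortho carbons (future C4a and C8) are therefore equivalent. On ring A'' one carbon ortho to the C8a'' oxygen is the axis carbon C8'', so only C4a'' is free. Each acylation has a single outcome.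
- **Forward order:** rings A and A'' are joined first. The ring A oxygen is put in by C–H borylation/oxidation. Both side chains (with rings B and B'') are attached by oxa-Michael addition. Rings C and C'' then close in one flask, and dealkylation ends the route.
- **Stereochemistry:** there is no stereocentre. The Z enol ethers come from anti addition and are consumed in the closure. The C6–C8'' axis becomes stereogenic only in the closure and is racemic.

Key step: step 7

Assumption: the target string fixes no configuration at the hindered C6–C8'' axis, so the racemate is made. O5 and O7 are carried as isopropyl ethers because these survive n-BuLi, offer the iridium catalyst no extra arene C–H, resist CF3CO2H and fall to BCl3.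

Step 1
Reactants: 1 3,5-dimethoxyphenol
Product: 2 2-iodo-3,5-dimethoxyphenol
Conditions: NIS (1.0 equiv), CH2Cl2, 0 °C
Reagents that add atoms: N-iodosuccinimide, O=C1CCC(=O)N1I
Why: Electrophilic aromatic iodination should favour one of the two equivalent carbons next to the small OH (para to a methoxy group) over the carbon wedged between both methoxy groups, one equivalent of NIS in the cold should stop at the mono-iodide, and any para isomer should be separable by chromatography.

Step 2
Reactants: 2 2-iodo-3,5-dimethoxyphenol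
Product: 3 2-iodo-3,5-dimethoxyphenyl acetate
Conditions: Ac2O, pyridine, rt
Reagents that add atoms: acetic anhydride, CC(=O)OC(C)=O
Why: Routine O-acetylation masks the acidic phenol from the arylzinc reagent with a group that zinc and iridium chemistry tolerate and that the alkaline peroxide of step 4 removes without a separate operation.

Step 3
Reactants: 4 1,3-diisopropoxybenzene; 3 2-iodo-3,5-dimethoxyphenyl acetate
Product: 7 2',6'-diisopropoxy-4,6-dimethoxybiphenyl-2-yl acetate, via (2,6-diisopropoxyphenyl)lithium 5 (not isolated), via (2,6-diisopropoxyphenyl)zinc chloride 6 (not isolated)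
Conditions: 4 (1.5 equiv), n-BuLi (1.4 equiv), THF, 0 °C → rt; ZnCl2 (1.5 equiv), THF, 0 °C → rt; then 3, Pd2(dba)3 (2 mol%), RuPhos (8 mol%), THF, 70 °C
Reagents that add atoms: n-butyllithium, [Li]CCCC (lithium of 5 only); ZnCl2 (zinc dichloride), Cl[Zn]Cl (zinc and chlorine of 6 only)
Why: Directed ortho-metalation of a resorcinol diether occurs at C2 between the two alkoxy groups, transmetalation to zinc gives a nucleophile free of the protodeboronation that plagues 2,6-dialkoxyphenylboronic acids, and Negishi coupling with a bulky dialkylbiarylphosphine on palladium is an established entry to tetra-ortho-substituted biaryls that leaves an aryl acetate untouched.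

Step 4
Reactants: 7 2',6'-diisopropoxy-4,6-dimethoxybiphenyl-2-yl acetate
Product: 9 2,6-diisopropoxy-4',6'-dimethoxybiphenyl-2',4-diol, via arylboronic pinacol ester 8 (not isolated)
Conditions: B2pin2 (1.0 equiv), [Ir(OMe)(cod)]2 (2 mol%), dtbpy (4 mol%), THF, 80 °C; then aq. NaOH, 30% H2O2, 0 °C → rt; then 1 M HCl
Reagents that add atoms: hydrogen peroxide, OO (the new phenol oxygen); bis(pinacolato)diboron, CC1(C)OB(OC1(C)C)B1OC(C)(C)C(C)(C)O1 (boryl group of 8 only)
Why: Iridium-catalysed C–H borylation is governed by sterics and can reach only the ring A hydrogen para to the axis, since both ring A'' hydrogens lie between two oxygen substituents and the other two ring A hydrogens are ortho to isopropoxy, and the customary oxidation of the boronate with alkaline H2O2 then gives the phenol while the same medium saponifies the aryl acetate.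

Step 5
Reactants: 9 2,6-diisopropoxy-4',6'-dimethoxybiphenyl-2',4-diol; 10 methyl 3-(4-methoxyphenyl)propiolate (3 equiv)
Product: 11 dimethyl (2Z,2'Z)-3,3'-{[2,6-diisopropoxy-4',6'-dimethoxybiphenyl-2',4-diyl]bis(oxy)}bis[3-(4-methoxyphenyl)acrylate]
Conditions: Cs2CO3 (30 mol%), DMF, 80 °C
Reagents that add atoms: none
Why: Base-catalysed oxa-Michael addition of a phenoxide to an arylpropiolate (the first half of the Ruhemann flavone synthesis) proceeds by anti addition, so aryloxy and ester groups end up cis (Z), which is also the less crowded isomer, and excess alkynoate should carry the slower 2'-phenoxide to completion.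

Step 6
Reactants: 11 dimethyl (2Z,2'Z)-3,3'-{[2,6-diisopropoxy-4',6'-dimethoxybiphenyl-2',4-diyl]bis(oxy)}bis[3-(4-methoxyphenyl)acrylate]
Product: 12 (2Z,2'Z)-3,3'-{[2,6-diisopropoxy-4',6'-dimethoxybiphenyl-2',4-diyl]bis(oxy)}bis[3-(4-methoxyphenyl)acrylic acid]
Conditions: LiOH (6 equiv), THF/MeOH/H2O, 40 °C; then cold 0.5 M HCl to pH 3
Reagents that add atoms: lithium hydroxide, [Li+].[OH-]
Why: In this ordinary saponification the β-carbon is shielded and deactivated by its anisyl and aryloxy substituents, so hydroxide should attack the ester carbonyl, and a cold, brief acidification spares the enol ethers.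

Step 7
Reactants: 12 (2Z,2'Z)-3,3'-{[2,6-diisopropoxy-4',6'-dimethoxybiphenyl-2',4-diyl]bis(oxy)}bis[3-(4-methoxyphenyl)acrylic acid]
Product: 14 5,7-diisopropoxy-6-[5,7-dimethoxy-2-(4-methoxyphenyl)-4-oxo-4H-chromen-8-yl]-2-(4-methoxyphenyl)-4H-chromen-4-one, via bis(trifluoroacetic) mixed anhydride 13 (not isolated)
Conditions: (CF3CO)2O (3 equiv), dry CH2Cl2, 0 °C → rt
Reagents that add atoms: trifluoroacetic anhydride, O=C(OC(=O)C(F)(F)F)C(F)(F)F (trifluoroacetyl groups of 13 only)
Why: (CF3CO)2O turns each carboxyl group into a mixed anhydride (13) that ionises to a β-aryloxy-β-arylacryloyl cation, which attacks the arene carbon ortho to its own enol-ether oxygen and rearomatises by proton loss, the water equivalent ending up in CF3CO2H. The closest known reaction is the closing stage of the Ruhemann flavone synthesis, an intramolecular Friedel–Crafts acylation of a 3-aryloxycinnamic acid, run here twice in one flask. Ring C closes as a six-membered ring by forming C4–C4a (arene carbon onto the acyl carbon, the C=O staying exocyclic, 6-exo), and ring C'' closes in the same mode by forming C4''–C4a''. No stereocentre is formed; the two ortho carbons of ring A are enantiotopic, so attack at either gives the same 6-linked constitution and only makes the C6–C8'' axis stereogenic in racemic form. On ring A'' regioselectivity is secured because the other carbon ortho to the C8a'' oxygen is the quaternary axis carbon C8'', and both attacked carbons are ortho or para to three oxygen donors. Chemoselectivity rests on the Z geometry, which holds the acyl group beside the aryloxy ring and away from the anisyl ring (whose ortho carbons are meta to OMe and unactivated), and on intramolecular acyl transfer outrunning trifluoroacetylation when the anhydride is kept to a small excess in the cold.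

Step 8
Reactants: 14 5,7-diisopropoxy-6-[5,7-dimethoxy-2-(4-methoxyphenyl)-4-oxo-4H-chromen-8-yl]-2-(4-methoxyphenyl)-4H-chromen-4-one
Product: 15 5,7-dihydroxy-6-[5-hydroxy-7-methoxy-2-(4-methoxyphenyl)-4-oxo-4H-chromen-8-yl]-2-(4-methoxyphenyl)-4H-chromen-4-one (CNP0146326.0)
Conditions: BCl3 (1 M in CH2Cl2, 10 equiv), CH2Cl2, −78 °C → rt; then ice-water
Reagents that add atoms: none
Why: Lewis-acid ether cleavage with BCl3 takes secondary alkyl aryl ethers and methyl ethers chelated to a peri carbonyl but leaves unchelated aryl methyl ethers, so O5, O7 and O5'' should be freed while the 7''-, 4'- and 4'''-methoxy groups stay, and the low temperature avoids a Wessely–Moser shift of the 6-linked unit.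

**Compound list**
1 | 3,5-dimethoxyphenol | COc1cc(O)cc(OC)c1 | starting material
2 | 2-iodo-3,5-dimethoxyphenol | COc1cc(O)c(I)c(OC)c1 | intermediate
3 | 2-iodo-3,5-dimethoxyphenyl acetate | COc1cc(OC(C)=O)c(I)c(OC)c1 | intermediate
4 | 1,3-diisopropoxybenzene | CC(C)Oc1cccc(OC(C)C)c1 | starting material
5 | (2,6-diisopropoxyphenyl)lithium | [Li]c1c(OC(C)C)cccc1OC(C)C | intermediate
6 | (2,6-diisopropoxyphenyl)zinc chloride | Cl[Zn]c1c(OC(C)C)cccc1OC(C)C | intermediate
7 | 2',6'-diisopropoxy-4,6-dimethoxybiphenyl-2-yl acetate | COc1cc(OC(C)=O)c(-c2c(OC(C)C)cccc2OC(C)C)c(OC)c1 | intermediate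
8 | 2',6'-diisopropoxy-4,6-dimethoxy-4'-(4,4,5,5-tetramethyl-1,3,2-dioxaborolan-2-yl)biphenyl-2-yl acetate | COc1cc(OC(C)=O)c(-c2c(OC(C)C)cc(B3OC(C)(C)C(C)(C)O3)cc2OC(C)C)c(OC)c1 | intermediate
9 | 2,6-diisopropoxy-4',6'-dimethoxybiphenyl-2',4-diol | COc1cc(O)c(-c2c(OC(C)C)cc(O)cc2OC(C)C)c(OC)c1 | intermediate
10 | methyl 3-(4-methoxyphenyl)propiolate | COC(=O)C#Cc1ccc(OC)cc1 | starting material
11 | dimethyl (2Z,2'Z)-3,3'-{[2,6-diisopropoxy-4',6'-dimethoxybiphenyl-2',4-diyl]bis(oxy)}bis[3-(4-methoxyphenyl)acrylate] | COc1ccc(/C(Oc2cc(OC(C)C)c(-c3c(OC)cc(OC)cc3O/C(=C\C(=O)OC)c3ccc(OC)cc3)c(OC(C)C)c2)=C/C(=O)OC)cc1 | intermediate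
12 | (2Z,2'Z)-3,3'-{[2,6-diisopropoxy-4',6'-dimethoxybiphenyl-2',4-diyl]bis(oxy)}bis[3-(4-methoxyphenyl)acrylic acid] | COc1ccc(/C(Oc2cc(OC(C)C)c(-c3c(OC)cc(OC)cc3O/C(=C\C(=O)O)c3ccc(OC)cc3)c(OC(C)C)c2)=C/C(=O)O)cc1 | intermediate
13 | bis(trifluoroacetic) mixed anhydride of 12 | COc1ccc(/C(Oc2cc(OC(C)C)c(-c3c(OC)cc(OC)cc3O/C(=C\C(=O)OC(=O)C(F)(F)F)c3ccc(OC)cc3)c(OC(C)C)c2)=C/C(=O)OC(=O)C(F)(F)F)cc1 | intermediate
14 | 5,7-diisopropoxy-6-[5,7-dimethoxy-2-(4-methoxyphenyl)-4-oxo-4H-chromen-8-yl]-2-(4-methoxyphenyl)-4H-chromen-4-one | COc1ccc(-c2cc(=O)c3c(OC(C)C)c(-c4c(OC)cc(OC)c5c(=O)cc(-c6ccc(OC)cc6)oc45)c(OC(C)C)cc3o2)cc1 | intermediate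
15 | 5,7-dihydroxy-6-[5-hydroxy-7-methoxy-2-(4-methoxyphenyl)-4-oxo-4H-chromen-8-yl]-2-(4-methoxyphenyl)-4H-chromen-4-one | COc1ccc(-c2cc(=O)c3c(O)c(-c4c(OC)cc(O)c5c(=O)cc(-c6ccc(OC)cc6)oc45)c(O)cc3o2)cc1 | target

Total step count: 8. Longest linear sequence: 8 steps (1 → 2 → 3 → 7 → 9 → 11 → 12 → 14 → 15).

**Steps most likely to fail**

**Step 3.**
- Risk: transmetalation and reductive elimination at a palladium centre that must carry two di-ortho-substituted aryl groups may be too slow. Homocoupling, loss of iodine by reduction and protonation of the zinc reagent could then take over.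
- Fallback: cross-coupling is replaced by ligand coupling at tetravalent lead (Pinhey arylation). This also makes steps 1 and 2 superfluous, because the aryl group is delivered from an aryloxy-lead species to the carbon ortho to the OH.
- The fallback sets out from aryllithium 5 and phenol 1. Quenching 5 with B(OiPr)3 and hydrolysing should give (2,6-diisopropoxyphenyl)boronic acid F1.
- Boron–lead exchange with Pb(OAc)4 (Hg(OAc)2 cat., CHCl3, 40 °C) should give (2,6-diisopropoxyphenyl)lead triacetate F2.
- Treating 1 with F2 in CHCl3/pyridine should give 2',6'-diisopropoxy-4,6-dimethoxybiphenyl-2-ol F3. Acetylation as in step 2 comes back to the route at 7.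

**Step 5.**
- Risk: the hindered 2'-phenoxide may add too slowly to an alkyne made electron-rich by the anisyl group. The reaction could then stall after the first addition, drift to attack through ring carbon with lactonisation, or lose Z/E control.
- Fallback: conjugate addition to the alkyne is replaced by copper-catalysed C–O coupling at a vinyl iodide, which keeps the alkene geometry.
- The fallback sets out from 10 and 9. Hydroiodination of 10 (NaI, AcOH, 110 °C, anti addition) should give methyl (Z)-3-iodo-3-(4-methoxyphenyl)acrylate F4.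
- Coupling of F4 (2.5 equiv) with 9 (CuI, N,N-dimethylglycine, Cs2CO3, dioxane, 80 °C) comes back to the route at 11.

**Step 7.**
- Risk: the second closure may lag behind the first, leaving one ring open. The still open, electron-rich ring may be trifluoroacetylated. Traces of water may protonate and hydrolyse an enol ether, with loss of the side chain.
- Fallback: the pyranones are closed from the other side, at O1–C2. The fallback sets out from 9.
- Double ortho-acetylation (Ac2O, BF3·OEt2, 70 °C, Fries-type acylation held ortho by the boron chelate) should give 3,3'-diacetyl-2,6-diisopropoxy-4',6'-dimethoxybiphenyl-2',4-diol F5.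
- Claisen–Schmidt condensation with 4-methoxybenzaldehyde (KOH, EtOH, rt) should give (2E,2'E)-1,1'-(2',4-dihydroxy-2,6-diisopropoxy-4',6'-dimethoxybiphenyl-3,3'-diyl)bis[3-(4-methoxyphenyl)prop-2-en-1-one] F6.
- Oxidative cyclisation (I2 cat., DMSO, 120 °C) comes back to the route at 14.

**Further compounds**
F1 | step 3 | (2,6-diisopropoxyphenyl)boronic acid | OB(O)c1c(OC(C)C)cccc1OC(C)C
F2 | step 3 | (2,6-diisopropoxyphenyl)lead triacetate | CC(=O)O[Pb](OC(C)=O)(OC(C)=O)c1c(OC(C)C)cccc1OC(C)C
F3 | step 3 | 2',6'-diisopropoxy-4,6-dimethoxybiphenyl-2-ol | COc1cc(O)c(-c2c(OC(C)C)cccc2OC(C)C)c(OC)c1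
F4 | step 5 | methyl (Z)-3-iodo-3-(4-methoxyphenyl)acrylate | COC(=O)/C=C(\I)c1ccc(OC)cc1
F5 | step 7 | 3,3'-diacetyl-2,6-diisopropoxy-4',6'-dimethoxybiphenyl-2',4-diol | CC(=O)c1c(O)cc(OC(C)C)c(-c2c(OC)cc(OC)c(C(C)=O)c2O)c1OC(C)C
F6 | step 7 | (2E,2'E)-1,1'-(2',4-dihydroxy-2,6-diisopropoxy-4',6'-dimethoxybiphenyl-3,3'-diyl)bis[3-(4-methoxyphenyl)prop-2-en-1-one] | COc1ccc(/C=C/C(=O)c2c(O)cc(OC(C)C)c(-c3c(OC)cc(OC)c(C(=O)/C=C/c4ccc(OC)cc4)c3O)c2OC(C)C)cc1
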